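**Assumption:** the target SMILES encodes (2R,3S,2''R,3''R). Ring A (4'-OMe) is 2,3-trans and ring B (4'-OH) is 2'',3''-cis, and the route is designed for exactly that. The aldol condensation in Step 7 is assumed to give the thermodynamic (E)-enone.

## Retrosynthesis
- Remove all five O-benzyl groups last by hydrogenolysis, leaving the per-benzylated 3,3''-biflavanone 14.
- Close ring B last (2''R, 3''R-cis) by a catalytic asymmetric intramolecular oxa-Michael addition of the 2'-hydroxy-α-(flavanon-3-yl)chalcone 13. Make 13 by MOM cleavage and aldol condensation of aryl ketone 11 with 4-benzyloxybenzaldehyde (12).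
- Form the C3–C3'' bond (ring A trans) by alkylating the lithium enolate of flavanone 6 with α-bromoketone 10.
- Make flavanone 6 first (2R) by asymmetric oxa-Michael cyclisation of chalcone 5. Make 10 from the same acetophenone 3 by MOM protection and bromination through the silyl enol ether.
- Ring order: A (2R), then C3–C3'' with A trans, then B (2''R, cis).

## Route

**Step 1**
Reactants: 1 (2',4',6'-trihydroxyacetophenone); 2 (benzyl bromide)
Product: 3 (2'-hydroxy-4',6'-bis(benzyloxy)acetophenone)
Conditions: BnBr (2.1 equiv), K2CO3, acetone, reflux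
Reagents that add atoms: benzyl bromide, BrCc1ccccc1
Why: The chelated 2'-OH is the least nucleophilic phenol, so Williamson O-benzylation occurs at the 4'- and 6'-OH; no stereocentres form.

**Step 2**
Reactants: 3; 4 (4-methoxybenzaldehyde)
Product: 5 ((E)-2'-hydroxy-4',6'-bis(benzyloxy)-4-methoxychalcone)
Conditions: KOH (excess), EtOH/H2O, rt
Reagents that add atoms: 4-methoxybenzaldehyde, COc1ccc(C=O)cc1 (carbon skeleton retained in the product)
Why: Claisen–Schmidt aldol condensation gives the thermodynamic E-enone; the extra base equivalents cover the chelated phenol.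

**Step 3**
Reactants: 5
Product: 6 ((2R)-5,7-bis(benzyloxy)-2-(4-methoxyphenyl)chroman-4-one)
Conditions: cinchona-derived bifunctional squaramide (10 mol%, pseudo-enantiomer chosen for the 2R sense), toluene, rt
Reagents that add atoms: none
Why: Enantioselective intramolecular oxa-Michael addition; the catalyst H-bonds the phenol and enone and fixes the enone face, setting C2 as R.

**Step 4**
Reactants: 3; 7 (chloromethyl methyl ether, MOMCl)
Product: 8 (2'-(methoxymethoxy)-4',6'-bis(benzyloxy)acetophenone)
Conditions: NaH, THF, 0 °C, then MOMCl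
Reagents that add atoms: MOMCl, ClCOC
Why: The 2'-OH must be masked, because a free phenoxide would cyclise onto the α-bromoketone to give a benzofuranone; O-alkylation creates no stereocentre.

**Step 5**
Reactants: 8; 9 (N-bromosuccinimide)
Product: 10 (2-bromo-1-[2-(methoxymethoxy)-4,6-bis(benzyloxy)phenyl]ethanone)
Conditions: LiHMDS (1.1 equiv), TMSCl (1.2 equiv), THF, −78 °C; then NBS (1.05 equiv), −78 °C to 0 °C
Reagents that add atoms: N-bromosuccinimide, O=C1CCC(=O)N1Br (LiHMDS and TMSCl leave no atoms in the product)
Why: Kinetic enolisation and O-silylation under base give the TMS enol ether in situ. NBS then brominates only the enol-ether carbon, so the very electron-rich trioxygenated ring is not brominated and the acid-labile MOM group never sees HBr; no stereocentre forms.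

**Step 6**
Reactants: 6; 10
Product: 11 ((2R,3S)-3-[2-aryl-2-oxoethyl]-5,7-bis(benzyloxy)-2-(4-methoxyphenyl)chroman-4-one, aryl = 2-MOMO-4,6-bis(benzyloxy)phenyl)
Conditions: LiHMDS (1.05 equiv), THF, −78 °C; then 10 (1.2 equiv), −78 °C to −40 °C
Reagents that add atoms: none (10 is the electrophile and its atoms are retained)
Why: SN2 alkylation of the flavanone lithium enolate forms the C3–C3'' bond; the 2-aryl group is pseudo-axial, so the electrophile attacks the opposite face and gives the 2,3-trans product (3S). Keeping the temperature at or below −40 °C prevents β-elimination (retro-oxa-Michael) of the enolate, which would racemise C2.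

**Step 7**
Reactants: 11; 12 (4-benzyloxybenzaldehyde)
Product: 13 ((E)-α-[(2R,3S)-flavanon-3-yl]-2'-hydroxychalcone, per-benzylated)
Conditions: 12 (3 equiv), conc. HCl (0.5 equiv), EtOH/THF, 50 °C
Reagents that add atoms: 4-benzyloxybenzaldehyde, O=Cc1ccc(OCc2ccccc2)cc1
Why: Acid hydrolyses the MOM acetal to free the 2'-OH and promotes Claisen–Schmidt condensation at the CH2 next to the aroyl group. Acid is used because base would racemise ring A by retro-oxa-Michael. Any aldol at ring A's tertiary C3 cannot dehydrate and simply reverts, so condensation occurs only at the CH2, giving the thermodynamic E-alkene, which is a prochiral acceptor for Step 8.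

**Step 8**
Reactants: 13
Product: 14 (per-benzylated (2R,3S,2''R,3''R)-3,3''-biflavanone)
Conditions: cinchona-derived squaramide (10 mol%), toluene, 0 °C to rt, short reaction time
Reagents that add atoms: none
Why: Catalyst-controlled intramolecular oxa-Michael addition delivers the phenol O to one face of the β-carbon and sets C2'' as R. The same catalyst protonates the resulting enol(ate) at C3'' kinetically, giving the 3''-substituent cis to the 2''-aryl (3''R), and mild, short conditions avoid equilibration; ring A (2R,3S) is unaffected, and any C3'' epimer is separable by chromatography.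

**Step 9**
Reactants: 14
Product: 15 (Sikokianin B)
Conditions: H2 (1 atm), 10% Pd/C, THF/MeOH, rt
Reagents that add atoms: none (H2 only)
Why: Neutral hydrogenolysis removes all five O-benzyl groups and keeps the 4'-OMe, both ketones and all four stereocentres; no base is present to epimerise the cis centre.

## Compound list
1 | 2',4',6'-trihydroxyacetophenone | CC(=O)c1c(O)cc(O)cc1O | starting material
2 | benzyl bromide | BrCc1ccccc1 | starting material
3 | 2'-hydroxy-4',6'-bis(benzyloxy)acetophenone | CC(=O)c1c(O)cc(OCc2ccccc2)cc1OCc1ccccc1 | intermediate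
4 | 4-methoxybenzaldehyde | COc1ccc(C=O)cc1 | starting material
5 | (E)-2'-hydroxy-4',6'-bis(benzyloxy)-4-methoxychalcone | COc1ccc(/C=C/C(=O)c2c(O)cc(OCc3ccccc3)cc2OCc2ccccc2)cc1 | intermediate
6 | (2R)-5,7-bis(benzyloxy)-2-(4-methoxyphenyl)chroman-4-one | COc1ccc([C@H]2CC(=O)c3c(OCc4ccccc4)cc(OCc4ccccc4)cc3O2)cc1 | intermediate
7 | chloromethyl methyl ether | ClCOC | starting material
8 | 2'-MOM-4',6'-bis(benzyloxy)acetophenone | CC(=O)c1c(OCOC)cc(OCc2ccccc2)cc1OCc1ccccc1 | intermediate
9 | N-bromosuccinimide | O=C1CCC(=O)N1Br | starting material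
10 | 2-bromo-1-[2-(methoxymethoxy)-4,6-bis(benzyloxy)phenyl]ethanone | BrCC(=O)c1c(OCOC)cc(OCc2ccccc2)cc1OCc1ccccc1 | intermediate
11 | (2R,3S)-3-(2-aryl-2-oxoethyl)flavanone | COc1ccc([C@@H]2Oc3cc(OCc4ccccc4)cc(OCc4ccccc4)c3C(=O)[C@H]2CC(=O)c2c(OCOC)cc(OCc3ccccc3)cc2OCc2ccccc2)cc1 | intermediate
12 | 4-benzyloxybenzaldehyde | O=Cc1ccc(OCc2ccccc2)cc1 | starting material
13 | (E)-2'-hydroxy-α-flavanonylchalcone (per-benzylated) | COc1ccc([C@@H]2Oc3cc(OCc4ccccc4)cc(OCc4ccccc4)c3C(=O)[C@H]2/C(=C\c2ccc(OCc3ccccc3)cc2)C(=O)c2c(O)cc(OCc3ccccc3)cc2OCc2ccccc2)cc1 | intermediate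
14 | per-benzylated (2R,3S,2''R,3''R)-3,3''-biflavanone | COc1ccc([C@@H]2Oc3cc(OCc4ccccc4)cc(OCc4ccccc4)c3C(=O)[C@H]2[C@H]2C(=O)c3c(OCc4ccccc4)cc(OCc4ccccc4)cc3O[C@H]2c2ccc(OCc3ccccc3)cc2)cc1 | intermediate
15 | Sikokianin B | COc1ccc([C@@H]2Oc3cc(O)cc(O)c3C(=O)[C@H]2[C@H]2C(=O)c3c(O)cc(O)cc3O[C@H]2c2ccc(O)cc2)cc1 | target

**Total steps:** 9. **Longest linear sequence:** 7 steps from compound 1 (1→3→5→6→11→13→14→15; the branch 1→3→8→10 also reaches 11 in 4 steps).

## Three steps most likely to fail
1. **Step 8 (ring-B oxa-Michael).** The hindered, α-branched enone may cyclise slowly or give the wrong C2''/C3'' diastereomer, and cis-to-trans epimerisation is a further risk. Fallback: cyclise non-selectively with a Brønsted acid (CSA, EtOH, reflux) to a mixture of ring-B diastereomers and isolate the (2''R,3''R) isomer by preparative HPLC. Because ring A is fixed, the diastereomers are separable without chiral phases.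
2. **Step 7 (MOM cleavage and condensation onto the hindered α-branched ketone).** Acid condensation may be slow, or the enone may cyclise prematurely to a racemic flavanone. Fallback: keep the MOM group and run a kinetic Ti-enolate aldol of 11 with 12 at −78 °C. Then remove the MOM group (ZnBr2, n-PrSH) and close ring B from the β-hydroxyketone by intramolecular Mitsunobu SN2 (inversion), choosing the diastereomer that gives 2''R,3''R.
3. **Step 6 (enolate alkylation with the α-bromoketone).** Proton transfer, halophilic attack or ring-opening of the enolate could compete. Fallback: form the same C3–CH2 bond by Cu(II)-mediated oxidative cross-coupling of the lithium enolate of 6 with the TMS enol ether of acetophenone 8, using an excess of 8 to suppress ring-A homodimerisation.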